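I decided to reckon the grey flask with one number instead of integrating equations. The proposal is that substrate goes to intermediate unaided, free catalyst turns intermediate into product, and free catalyst is lost to spent catalyst A and, with substrate, to spent catalyst B.

| flask | substrate | free catalyst | temperature | remark | time |
|---|---|---|---|---|---|
| grey | 0.86 M | 7 mM | 35 °C | the very flask that is asked about, followed so far |  |
| red | 0.43 M | 7 mM | 20 °C | run made earlier |  |
| flask | 0.86 M | 7.0 mM | 35 °C |  | 8.0 h |

| run | time / min | product / % |
|---|---|---|
| grey | 50.0 | 50.6 |
| grey | 150 | 49.5 |
| grey | 240 | 50.4 |
| grey | 360 | 50.0 |
| red | 15.0 | 22.4 |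
| red | 40.0 | 50.1 |
| red | 50.0 | 54.7 |
| red | 80.0 | 62.5 |

(readings scatter by 0.5 percentage points)

- theta: change nothing and wait 15 h more
- zeta: at 8.0 h add free catalyst, 50.0 % of the amount charged, then wait 15 h
- alpha: at 8.0 h raise the temperature by 20 K, then wait 15 h
- epsilon: at 8.0 h take out 90 % of the product then present, then wait 15 h

* product, in percent of the substrate first charged, at 8.0 h
* the option that brings most further product ("none" if no option brings more than 2 percentage points) (theta / zeta / alpha / epsilon / none)
* product present, with what was taken out counted in, in percent of the substrate first charged, after alpha
* product present, with what was taken out counted in, in percent of the substrate first charged, after epsilon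

- product that was removed still counts
- steps that have been proposed: free catalyst + intermediate -> free catalyst + product; free catalyst -> spent catalyst A; substrate + free catalyst -> spent catalyst B; substrate -> intermediate
- additions bring no volume worth counting

The grey readings went from 50.6 % at 50.0 min to 50.0 % at 360 min, against a scatter of 0.5 percentage points, so I took that flask as stopped, at a mean of 50.1 % of the charge. The red flask reached 62.5 %, higher than the grey mean, so I read the grey stop as lost catalyst, not a ceiling. If each bit of catalyst exposure converts the same share of what remains, a pseudo-first-order picture, the logarithm of the reciprocal of the unconverted fraction gives 0.696. This is my catalyst dose, the number of e-foldings of the unconverted charge bought by the catalyst's working life.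

Theta, alpha and epsilon bring no new catalyst, so I expected product to stay near 50.1 %. Zeta adds 50.0 % of the catalyst charge, so by my scaling 50.0 % of the dose, and from that I reckoned 15 points more. Was one number enough? The red flask, with the same catalyst charge, gives 0.981 from its reading at 80.0 min, larger than the grey dose, but it differs from the grey flask in both temperature and substrate charge. So I held the grey dose to the grey temperature and substrate charge, and there I scaled it with the catalyst charge.

The forecast gave 50.1 % at 8.0 h, zeta as best, 50.1 % after alpha and 50.1 % after epsilon, with 10 to 15 further points from zeta: “Fresh catalyst is the only option that acts on the remaining material”.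

The grey flask gave 50.6 % at 8.0 h, 50.6 % after alpha and 50.6 % after epsilon, and zeta was best, with 24 points further against my 15 points. At 480 min it held intermediate 49.2 %, substrate 0 % and free catalyst 0 %.

    free catalyst + intermediate → free catalyst + product (k = 28.0 M⁻¹ min⁻¹, Ea = 47.0 kJ mol⁻¹)
    free catalyst → spent catalyst A (k = 0.150 min⁻¹, Ea = 82.0 kJ mol⁻¹)
    substrate + free catalyst → spent catalyst B (k = 0.280 M⁻¹ min⁻¹, Ea = 47.0 kJ mol⁻¹)
    substrate → intermediate (k = 0.580 min⁻¹, Ea = 96.0 kJ mol⁻¹)
    (constants at 35 °C)

The neighbour flask with 0.028 M of free catalyst has 4.00 times the charge, so the scaled dose is 2.78, from which I reckon 6.20 % unconverted; that flask stood at product 92.0 % with intermediate 7.10 %.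

The runs were generated by integration with constants of no real substance; scatter was added.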